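**Plan**

- Retrosynthesis: ring A is cut at C1–C2 and C5–C6 (retro-Diels–Alder, methanol added back), then the depside C(=O)–O bond, then the alkyne–CO2H bond and the triple bond itself (back to an aldehyde).
- Enabling feature: in ring A the ester carbon sits on C1, OH on C2 and OMe on C4 (meta to each other) and the 2-oxoheptyl chain on C6. C1/C6 therefore map onto the α/β carbons of an ynoate, and C2–C5 onto a 1,3-dioxygenated butadiene at the ketene acetal level.
- Forward: the ketal-masked ynoic acid is built from ethyl 3-oxooctanoate (steps 1–4) and joined to the 4-OH of benzyl olivetolate (steps 5–6). Ring A is then closed on the intact depside ester (step 8); ring B is bought as olivetolic acid.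
- End game: ketal hydrolysis, then hydrogenolysis of the single benzyl ester (steps 9–10).
- Stereochemistry: the target has no stereocentre and no stereogenic double bond, so none has to be set.

Key step: step 8

Remark: ring B is carried with its chelated 2-OH free, since acylation of benzyl 2,4-dihydroxy-6-alkylbenzoates goes to the 4-OH. Diene 13 is used as obtained, because its ketene acetal geometry is lost on aromatisation.

**Route**

Step 1
Reactants: 1 ethyl 3-oxooctanoate
Product: 2 ethyl (2-pentyl-1,3-dioxolan-2-yl)acetate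
Conditions: HOCH2CH2OH (3 equiv), p-TsOH·H2O (cat.), toluene, reflux, Dean–Stark
Reagents that add atoms: ethylene glycol, OCCO
Why: Acid-catalysed ketalisation with azeotropic removal of water is selective for the ketone of a β-keto ester and masks it, so that the later propargylic CH2 cannot drift to an allenyl ketone.

Step 2
Reactants: 2 ethyl (2-pentyl-1,3-dioxolan-2-yl)acetate
Product: 3 (2-pentyl-1,3-dioxolan-2-yl)acetaldehyde
Conditions: i-Bu2AlH (1.1 equiv), CH2Cl2, −78 °C; MeOH, then aq. KNaC4H4O6
Reagents that add atoms: none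
Why: Partial ester reduction with i-Bu2AlH at −78 °C should stop at the aldehyde because the tetrahedral aluminium hemiacetal, chelated by a dioxolane oxygen, survives until the quench.

Step 3
Reactants: 3 (2-pentyl-1,3-dioxolan-2-yl)acetaldehyde
Product: 4 2-(3,3-dibromoprop-2-en-1-yl)-2-pentyl-1,3-dioxolane
Conditions: CBr4 (2 equiv), PPh3 (4 equiv), Et3N, CH2Cl2, 0 °C
Reagents that add atoms: carbon tetrabromide, BrC(Br)(Br)Br
Why: Corey–Fuchs (Ramirez) dibromoolefination, in which Ph3P=CBr2 made from CBr4 and PPh3 undergoes a Wittig reaction with the aldehyde while Et3N buffers the acidic phosphorus by-products and so protects the ketal.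

Step 4
Reactants: 4 2-(3,3-dibromoprop-2-en-1-yl)-2-pentyl-1,3-dioxolane
Product: 7 4-(2-pentyl-1,3-dioxolan-2-yl)but-2-ynoic acid, via lithium acetylide 5 (not isolated), via lithium carboxylate 6 (not isolated)
Conditions: n-BuLi (2.2 equiv), THF, −78 to 0 °C; CO2, −78 °C; cold 1 M HCl to pH 3, rapid extraction
Reagents that add atoms: carbon dioxide, O=C=O
Why: Second stage of the Corey–Fuchs homologation, in which Br/Li exchange and Fritsch–Buttenberg–Wiechell rearrangement give the alkyne, the second equivalent of n-BuLi forms acetylide 5, and carboxylation with CO2 gives the ynoate.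

Step 5
Reactants: 8 olivetolic acid (2,4-dihydroxy-6-pentylbenzoic acid)
Product: 9 benzyl 2,4-dihydroxy-6-pentylbenzoate
Conditions: BnBr (1.05 equiv), KHCO3 (1.1 equiv), DMF, rt
Reagents that add atoms: benzyl bromide, BrCc1ccccc1
Why: SN2 O-alkylation of the carboxylate; KHCO3 deprotonates only the carboxylic acid, so both phenols stay free, and room temperature avoids decarboxylation of the β-resorcylic acid.

Step 6
Reactants: 7 4-(2-pentyl-1,3-dioxolan-2-yl)but-2-ynoic acid; 9 benzyl 2,4-dihydroxy-6-pentylbenzoate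
Product: 10 benzyl 2-hydroxy-6-pentyl-4-{[4-(2-pentyl-1,3-dioxolan-2-yl)but-2-ynoyl]oxy}benzoate
Conditions: DCC (1.1 equiv), DMAP (5 mol%), CH2Cl2, −20 to 0 °C
Reagents that add atoms: none
Why: Steglich esterification; the 2-OH of 9 is tied up in a hydrogen bond to the adjacent ester carbonyl, so acylation should go to the free 4-OH as in classical depside couplings, and the unhindered ynoic acid is activated cold to limit conjugate addition.

Step 7
Reactants: 11 methyl (E)-3-methoxybut-2-enoate
Product: 13 1,3-dimethoxy-1-(trimethylsilyloxy)buta-1,3-diene, via lithium dienolate 12 (not isolated)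
Conditions: LiN(i-Pr)2 (1.1 equiv), THF, −78 °C; Me3SiCl, −78 °C to rt; bulb-to-bulb distillation, used at once
Reagents that add atoms: chlorotrimethylsilane, C[Si](C)(C)Cl
Why: Kinetic γ-deprotonation of the vinylogous ester gives the extended dienolate, and O-silylation with Me3SiCl gives the vinylogous silyl ketene acetal (Brassard-type diene).

Step 8
Reactants: 10 benzyl 2-hydroxy-6-pentyl-4-{[4-(2-pentyl-1,3-dioxolan-2-yl)but-2-ynoyl]oxy}benzoate; 13 1,3-dimethoxy-1-(trimethylsilyloxy)buta-1,3-diene
Product: 16 benzyl 2-hydroxy-4-({2-hydroxy-4-methoxy-6-[(2-pentyl-1,3-dioxolan-2-yl)methyl]benzoyl}oxy)-6-pentylbenzoate, via cyclohexadiene cycloadduct 14 (not isolated), via ring A trimethylsilyl ether 15 (not isolated)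
Conditions: 13 (4 equiv), toluene, 120 °C, sealed tube; then aq. NH4Cl, THF, rt
Reagents that add atoms: none
Why: The electron-rich diene 13 and the electron-poor aryl ynoate 10 should combine in a thermal, asynchronous normal-demand Diels–Alder reaction in which bonding between the diene CH2 terminus and the ynoate β-carbon leads, so the ketene acetal carbon ends on the α-carbon and the future C2 oxygen sits next to the ester. The closest known reaction type is the benzannulation of Brassard-type silyl ketene acetal dienes with alkynoates and ynolides to give resorcylates. Ring A closes in one intermolecular (4+2) event that forms C1–C2 and C5–C6 together to give 1,4-cyclohexadiene 14, which aromatises by 1,4-elimination of methanol from the mixed acetal carbon to silyl ether 15, and the mild aqueous work-up then frees the C2 phenol. No stereocentre survives, because the acetal carbon of 14 becomes aromatic C2. The step needs regioselectivity (OH ortho to the ester) and chemoselectivity (cycloaddition before attack on the aryl ester or the ketal); the first follows from the matched polarisation of the partners, the second from the absence of any Lewis acid, and the dioxolane blocks prototropic drift of the ynoate. The aryl ester makes the alkyne a better dienophile than an alkyl ester would, and the chelated ring B phenol is a poor proton donor towards the diene, whose excess covers any loss.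

Step 9
Reactants: 16 benzyl 2-hydroxy-4-({2-hydroxy-4-methoxy-6-[(2-pentyl-1,3-dioxolan-2-yl)methyl]benzoyl}oxy)-6-pentylbenzoate
Product: 17 benzyl 2-hydroxy-4-{[2-hydroxy-4-methoxy-6-(2-oxoheptyl)benzoyl]oxy}-6-pentylbenzoate
Conditions: PPTS (0.3 equiv), acetone–H2O (9:1), 50 °C
Reagents that add atoms: water, O
Why: Acid-catalysed ketal hydrolysis of a dialkyl ketone dioxolane; the buffered acid PPTS should spare both esters and the chelated phenols and is too weak to drive closure of the freed ketone onto the depside carbonyl.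

Step 10
Reactants: 17 benzyl 2-hydroxy-4-{[2-hydroxy-4-methoxy-6-(2-oxoheptyl)benzoyl]oxy}-6-pentylbenzoate
Product: 18 2-hydroxy-4-{[2-hydroxy-4-methoxy-6-(2-oxoheptyl)benzoyl]oxy}-6-pentylbenzoic acid (CNP0358566.0)
Conditions: H2 (1 atm), Pd/C (10 wt% Pd), EtOAc, rt
Reagents that add atoms: none
Why: Hydrogenolysis of the benzyl ester C–O bond over palladium on carbon under neutral conditions; the aryl ester, the aliphatic ketone and the arenes should not be reduced at 1 atm and room temperature.

**Compound list**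

1 | ethyl 3-oxooctanoate | CCCCCC(=O)CC(=O)OCC | starting material
2 | ethyl (2-pentyl-1,3-dioxolan-2-yl)acetate | CCCCCC1(CC(=O)OCC)OCCO1 | intermediate
3 | (2-pentyl-1,3-dioxolan-2-yl)acetaldehyde | CCCCCC1(CC=O)OCCO1 | intermediate
4 | 2-(3,3-dibromoprop-2-en-1-yl)-2-pentyl-1,3-dioxolane | CCCCCC1(CC=C(Br)Br)OCCO1 | intermediate
5 | [3-(2-pentyl-1,3-dioxolan-2-yl)prop-1-yn-1-yl]lithium | CCCCCC1(CC#C[Li])OCCO1 | intermediate
6 | lithium 4-(2-pentyl-1,3-dioxolan-2-yl)but-2-ynoate | [Li+].CCCCCC1(CC#CC(=O)[O-])OCCO1 | intermediate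
7 | 4-(2-pentyl-1,3-dioxolan-2-yl)but-2-ynoic acid | CCCCCC1(CC#CC(=O)O)OCCO1 | intermediate
8 | olivetolic acid (2,4-dihydroxy-6-pentylbenzoic acid) | CCCCCc1cc(O)cc(O)c1C(=O)O | starting material
9 | benzyl 2,4-dihydroxy-6-pentylbenzoate | CCCCCc1cc(O)cc(O)c1C(=O)OCc1ccccc1 | intermediate
10 | benzyl 2-hydroxy-6-pentyl-4-{[4-(2-pentyl-1,3-dioxolan-2-yl)but-2-ynoyl]oxy}benzoate | CCCCCC1(CC#CC(=O)Oc2cc(O)c(C(=O)OCc3ccccc3)c(CCCCC)c2)OCCO1 | intermediate
11 | methyl (E)-3-methoxybut-2-enoate | CO/C(C)=C/C(=O)OC | starting material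
12 | lithium 1,3-dimethoxybuta-1,3-dien-1-olate | C=C(OC)C=C(OC)O[Li] | intermediate
13 | 1,3-dimethoxy-1-(trimethylsilyloxy)buta-1,3-diene (ketene acetal geometry undefined) | C=C(OC)C=C(OC)O[Si](C)(C)C | intermediate
14 | benzyl 4-[({4,6-dimethoxy-2-[(2-pentyl-1,3-dioxolan-2-yl)methyl]-6-(trimethylsilyloxy)cyclohexa-1,4-dien-1-yl}carbonyl)oxy]-2-hydroxy-6-pentylbenzoate (racemic) | CCCCCC1(CC2=C(C(=O)Oc3cc(O)c(C(=O)OCc4ccccc4)c(CCCCC)c3)C(OC)(O[Si](C)(C)C)C=C(OC)C2)OCCO1 | intermediate
15 | benzyl 2-hydroxy-4-({4-methoxy-2-[(2-pentyl-1,3-dioxolan-2-yl)methyl]-6-(trimethylsilyloxy)benzoyl}oxy)-6-pentylbenzoate | CCCCCC1(Cc2cc(OC)cc(O[Si](C)(C)C)c2C(=O)Oc2cc(O)c(C(=O)OCc3ccccc3)c(CCCCC)c2)OCCO1 | intermediate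
16 | benzyl 2-hydroxy-4-({2-hydroxy-4-methoxy-6-[(2-pentyl-1,3-dioxolan-2-yl)methyl]benzoyl}oxy)-6-pentylbenzoate | CCCCCC1(Cc2cc(OC)cc(O)c2C(=O)Oc2cc(O)c(C(=O)OCc3ccccc3)c(CCCCC)c2)OCCO1 | intermediate
17 | benzyl 2-hydroxy-4-{[2-hydroxy-4-methoxy-6-(2-oxoheptyl)benzoyl]oxy}-6-pentylbenzoate | CCCCCC(=O)Cc1cc(OC)cc(O)c1C(=O)Oc1cc(O)c(C(=O)OCc2ccccc2)c(CCCCC)c1 | intermediate
18 | 2-hydroxy-4-{[2-hydroxy-4-methoxy-6-(2-oxoheptyl)benzoyl]oxy}-6-pentylbenzoic acid | CCCCCC(=O)Cc1cc(OC)cc(O)c1C(=O)Oc1cc(O)c(C(=O)O)c(CCCCC)c1 | target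

**Step count**

Total steps: 10. Longest linear sequence: 8 steps (1, 2, 3, 4, 6, 8, 9, 10).

**Steps most likely to fail**

For step 8, the internal ynoate may react so slowly that the diene is lost to silyl migration and hydrolysis first. Aromatisation may also proceed by loss of trimethylsilanol instead of methanol, leaving a methyl ether on C2. The fallback sets out from 10 and replaces the acyclic diene by 5,5-dimethyl-1,3-bis(trimethylsilyloxy)cyclohexa-1,3-diene F1, made from 5,5-dimethylcyclohexane-1,3-dione with LiN(i-Pr)2 and Me3SiCl. Heating 10 with F1 at 140 °C should give the bicyclo[2.2.2]octadiene cycloadduct F2, which expels 2-methylpropene in a retro-Diels–Alder reaction. Aromatisation then involves no choice of leaving group and gives the ring A bis(trimethylsilyl) ether F3. Aqueous NH4Cl work-up should give the 2,4-dihydroxy depside F4. Mitsunobu methylation (MeOH, PPh3, diisopropyl azodicarboxylate, THF, 0 °C) at its only non-chelated phenol comes back to the route at 16.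

For step 6, the activated ynoic acid may rearrange to the N-acylurea, may suffer conjugate addition of DMAP or of the phenol, or may isomerise to the allenoate under the basic catalyst. The fallback sets out from 7 and moves the activation out of the coupling flask. 1-Chloro-N,N,2-trimethylprop-1-en-1-amine in CH2Cl2 at 0 °C should give, under neutral conditions, 4-(2-pentyl-1,3-dioxolan-2-yl)but-2-ynoyl chloride F5. F5 is added to phenol 9 and 2,6-lutidine at −20 °C without any nucleophilic catalyst, which comes back to the route at 10.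

For step 3, acid released from the bromophosphonium by-products may open the dioxolane, and the β-ketal aldehyde may eliminate or self-condense before the Wittig reaction. The fallback sets out from 3 and uses a Seyferth–Gilbert homologation in place of the dibromoolefin. Dimethyl (1-diazo-2-oxopropyl)phosphonate with K2CO3 in MeOH at rt should give 2-pentyl-2-(prop-2-yn-1-yl)-1,3-dioxolane F6. Deprotonation with n-BuLi (THF, −78 °C), CO2 and cold acidification (through 5 and 6) comes back to the route at 7.

**Further compounds**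

F1 | step 8 | 5,5-dimethyl-1,3-bis(trimethylsilyloxy)cyclohexa-1,3-diene | CC1(C)CC(O[Si](C)(C)C)=CC(O[Si](C)(C)C)=C1
F2 | step 8 | benzyl 4-[({8,8-dimethyl-3-[(2-pentyl-1,3-dioxolan-2-yl)methyl]-1,5-bis(trimethylsilyloxy)bicyclo[2.2.2]octa-2,5-dien-2-yl}carbonyl)oxy]-2-hydroxy-6-pentylbenzoate (racemic) | C[Si](C)(C)OC12C=C(O[Si](C)(C)C)C(C(C)(C)C1)C(CC1(CCCCC)OCCO1)=C2C(=O)Oc1cc(O)c(C(=O)OCc2ccccc2)c(CCCCC)c1
F3 | step 8 | benzyl 2-hydroxy-4-({2-[(2-pentyl-1,3-dioxolan-2-yl)methyl]-4,6-bis(trimethylsilyloxy)benzoyl}oxy)-6-pentylbenzoate | CCCCCC1(Cc2cc(O[Si](C)(C)C)cc(O[Si](C)(C)C)c2C(=O)Oc2cc(O)c(C(=O)OCc3ccccc3)c(CCCCC)c2)OCCO1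
F4 | step 8 | benzyl 4-({2,4-dihydroxy-6-[(2-pentyl-1,3-dioxolan-2-yl)methyl]benzoyl}oxy)-2-hydroxy-6-pentylbenzoate | CCCCCC1(Cc2cc(O)cc(O)c2C(=O)Oc2cc(O)c(C(=O)OCc3ccccc3)c(CCCCC)c2)OCCO1
F5 | step 6 | 4-(2-pentyl-1,3-dioxolan-2-yl)but-2-ynoyl chloride | CCCCCC1(CC#CC(=O)Cl)OCCO1
F6 | step 3 | 2-pentyl-2-(prop-2-yn-1-yl)-1,3-dioxolane | CCCCCC1(CC#C)OCCO1
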